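**Retrosynthetic overview**

- Ring C of the flavone is closed last, by acid hydrolysis and cyclodehydration of a β‑enaminone. The enaminone comes from hydrogenolysis (N–O bond and two O‑benzyl bonds) of a 3‑aryl‑5‑(4‑methoxyphenyl)isoxazole.
- The isoxazole is disconnected by a [3+2] cycloaddition into 2,4‑bis(benzyloxy)‑3,5,6‑trimethoxybenzonitrile oxide and 4‑ethynylanisole. This forms the future C3–C4 and O–C2 bonds and delivers the C2–C3–C4 unit as a masked 1,3‑diketone.
- Structural feature used: C4 is attached to C4a of ring A, and C4a lies between the two oxygen‑bearing carbons C5 and C8a. A nitrile oxide on such a doubly ortho‑alkoxylated carbon is shielded against dimerisation, and ring A is fully substituted, so it cannot be halogenated when the dipole is generated.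
- The nitrile oxide comes from the oxime of a hexasubstituted benzaldehyde, built from 1,2,4,5‑tetramethoxybenzene by lithiation/oxidation, para‑formylation, chelation‑controlled mono‑O‑demethylation and dibenzylation.
- Ring order: rings A and B are purchased; the temporary isoxazole ring is formed in step 7; the pyranone ring C in step 9.

Key step: step 7

Assumption: the nitrile oxide, like other 2,6‑dialkoxybenzonitrile oxides, is taken to be persistent enough to survive a cold aqueous work‑up and to be used without chromatography.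

**Route**

Step 1
Reactants: 1 1,2,4,5‑tetramethoxybenzene
Product: 4 2,3,5,6‑tetramethoxyphenol, via (2,3,5,6‑tetramethoxyphenyl)lithium 2 (not isolated), via dimethyl (2,3,5,6‑tetramethoxyphenyl)boronate 3 (not isolated)
Conditions: n‑BuLi, THF, 0 °C to rt; B(OMe)3, −78 °C to rt; AcOH, 30% aq. H2O2, 0 °C to rt
Reagents that add atoms: hydrogen peroxide (OO)
Why: Directed ortho‑lithiation removes one of the two equivalent ring hydrogens, each flanked by two methoxy groups, and borylation followed by peroxide oxidation of the aryl boronate (1,2‑shift of aryl from boron to oxygen) installs the hydroxyl, a standard arene‑to‑phenol sequence.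

Step 2
Reactants: 4 2,3,5,6‑tetramethoxyphenol
Product: 5 4‑hydroxy‑2,3,5,6‑tetramethoxybenzaldehyde
Conditions: Cl2CHOMe, TiCl4, CH2Cl2, −10 to 0 °C; then ice/aq. HCl
Reagents that add atoms: dichloromethyl methyl ether (COC(Cl)Cl); water (O)
Why: Rieche formylation: the single free ring position is para to the hydroxyl and ortho to two methoxy groups, so it is strongly activated and the only site open to the small chloro(methoxy)carbenium electrophile, and aqueous hydrolysis of the resulting α‑chloro ether delivers the aldehyde, whose oxygen therefore comes from water.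

Step 3
Reactants: 5 4‑hydroxy‑2,3,5,6‑tetramethoxybenzaldehyde
Product: 6 2,4‑dihydroxy‑3,5,6‑trimethoxybenzaldehyde
Conditions: BCl3 (2.5 equiv), CH2Cl2, −78 to 0 °C; then H2O
Reagents that add atoms: none
Why: Chelation‑controlled Lewis‑acid ether cleavage: BCl3 bridges the aldehyde oxygen and one of the two symmetry‑equivalent ortho methoxy oxygens, chloride removes that methyl by SN2, and the six‑membered boron chelate so formed ties up the carbonyl and protects the second ortho methoxy group, while the non‑chelated methoxy groups at C3 and C5 should react much more slowly at low temperature.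

Step 4
Reactants: 6 2,4‑dihydroxy‑3,5,6‑trimethoxybenzaldehyde; 7 benzyl bromide
Product: 8 2,4‑bis(benzyloxy)‑3,5,6‑trimethoxybenzaldehyde
Conditions: K2CO3, DMF, 60 °C, N2
Reagents that add atoms: benzyl bromide 7 (BrCc1ccccc1)
Why: Williamson ether synthesis; both phenoxides, including the hydrogen‑bonded one ortho to the aldehyde, are alkylated by the reactive benzylic bromide in DMF.

Step 5
Reactants: 8 2,4‑bis(benzyloxy)‑3,5,6‑trimethoxybenzaldehyde
Product: 9 (E)‑2,4‑bis(benzyloxy)‑3,5,6‑trimethoxybenzaldehyde oxime
Conditions: NH2OH·HCl, NaOAc, EtOH–H2O, 60 °C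
Reagents that add atoms: hydroxylamine hydrochloride (Cl.NO)
Why: Condensation of an aldehyde with hydroxylamine to the aldoxime, which proceeds even for 2,6‑disubstituted benzaldehydes and should give the more stable E isomer.

Step 6
Reactants: 9 (E)‑2,4‑bis(benzyloxy)‑3,5,6‑trimethoxybenzaldehyde oxime
Product: 11 2,4‑bis(benzyloxy)‑3,5,6‑trimethoxybenzonitrile oxide, via hydroximoyl chloride 10 (not isolated)
Conditions: NCS, cat. pyridine, CHCl3, rt; then Et3N, 0 °C; cold aqueous wash
Reagents that add atoms: none
Why: Chlorination of the aldoxime at carbon by NCS and 1,3‑dehydrochlorination with Et3N (the Huisgen route to nitrile oxides); ring A carries no hydrogen, so ring chlorination cannot compete, and the two ortho alkoxy groups make the dipole persistent enough for work‑up.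

Step 7
Reactants: 11 2,4‑bis(benzyloxy)‑3,5,6‑trimethoxybenzonitrile oxide; 12 4‑ethynylanisole
Product: 13 3‑[2,4‑bis(benzyloxy)‑3,5,6‑trimethoxyphenyl]‑5‑(4‑methoxyphenyl)isoxazole
Conditions: toluene, 80 °C, N2; equimolar amounts, the solution of 11 added slowly to the solution of 12
Reagents that add atoms: none
Why: Thermal Huisgen 1,3‑dipolar cycloaddition of an aryl nitrile oxide to a terminal aryl alkyne, a well‑known reaction class: the dipole carbon (future C4) bonds to the terminal alkyne carbon (future C3) and the dipole oxygen to the anisyl‑bearing carbon (future C2) in one concerted, asynchronous [π4s+π2s] event in which every atom of both partners ends up in the product. The isoxazole ring is closed by this intermolecular [3+2] annulation, both ring bonds forming in the same step with no open‑chain intermediate. No stereocentre is created. The selectivity needed is regiochemical (3,5‑ over 3,4‑diaryl isoxazole): the largest LUMO coefficient of the dipole lies on carbon and the largest HOMO coefficient of the electron‑rich arylacetylene on the terminal CH, which is also the less hindered end for the crowded dipole carbon, so orbital and steric effects both favour the 3,5‑isomer. The benzyloxy group at C2 and the methoxy group at C6 of the dipole flank the CNO unit and slow dimerisation to the furoxan, so the dipole should survive the heating that a hindered cycloaddition needs. Slow addition keeps the dipole dilute relative to the alkyne at all times, which further disfavours the bimolecular dimerisation, and the temperature stays below that of the nitrile oxide–isocyanate rearrangement.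

Step 8
Reactants: 13 3‑[2,4‑bis(benzyloxy)‑3,5,6‑trimethoxyphenyl]‑5‑(4‑methoxyphenyl)isoxazole
Product: 14 (Z)‑3‑amino‑3‑(2,4‑dihydroxy‑3,5,6‑trimethoxyphenyl)‑1‑(4‑methoxyphenyl)prop‑2‑en‑1‑one
Conditions: H2 (1 atm), 10% Pd/C, EtOAc–EtOH, rt; filtered under N2 and used crude
Reagents that add atoms: none
Why: Heterogeneous catalytic hydrogenolysis cleaves the weak N–O bond of the isoxazole to the Z‑configured, hydrogen‑bonded β‑enaminone and removes both benzyl ethers, while the vinylogous amide should resist further reduction at atmospheric pressure.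

Step 9
Reactants: 14 (Z)‑3‑amino‑3‑(2,4‑dihydroxy‑3,5,6‑trimethoxyphenyl)‑1‑(4‑methoxyphenyl)prop‑2‑en‑1‑one
Product: 16 7‑hydroxy‑4',5,6,8‑tetramethoxyflavone, via 1,3‑diketone 15 (not isolated)
Conditions: 2 M aq. HCl, EtOH, reflux
Reagents that add atoms: water (O)
Why: Acid hydrolysis of the enaminone to the 1,3‑diketone followed by cyclodehydration (the closing stage of the Baker–Venkataraman flavone synthesis): the C8a hydroxyl adds to the anisoyl carbonyl (6‑exo‑trig) and loss of water gives the pyranone, and since the only free ortho oxygen is the one at C8a a single flavone can form.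

**Compound list**

1 | 1,2,4,5‑tetramethoxybenzene | COc1cc(OC)c(OC)cc1OC | starting material
2 | (2,3,5,6‑tetramethoxyphenyl)lithium | [Li]c1c(OC)c(OC)cc(OC)c1OC | intermediate
3 | dimethyl (2,3,5,6‑tetramethoxyphenyl)boronate | COB(OC)c1c(OC)c(OC)cc(OC)c1OC | intermediate
4 | 2,3,5,6‑tetramethoxyphenol | Oc1c(OC)c(OC)cc(OC)c1OC | intermediate
5 | 4‑hydroxy‑2,3,5,6‑tetramethoxybenzaldehyde | O=Cc1c(OC)c(OC)c(O)c(OC)c1OC | intermediate
6 | 2,4‑dihydroxy‑3,5,6‑trimethoxybenzaldehyde | O=Cc1c(O)c(OC)c(O)c(OC)c1OC | intermediate
7 | benzyl bromide | BrCc1ccccc1 | starting material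
8 | 2,4‑bis(benzyloxy)‑3,5,6‑trimethoxybenzaldehyde | O=Cc1c(OCc2ccccc2)c(OC)c(OCc2ccccc2)c(OC)c1OC | intermediate
9 | (E)‑2,4‑bis(benzyloxy)‑3,5,6‑trimethoxybenzaldehyde oxime | O/N=C/c1c(OCc2ccccc2)c(OC)c(OCc2ccccc2)c(OC)c1OC | intermediate
10 | (Z)‑2,4‑bis(benzyloxy)‑N‑hydroxy‑3,5,6‑trimethoxybenzimidoyl chloride (hydroximoyl chloride) | O/N=C(\Cl)c1c(OCc2ccccc2)c(OC)c(OCc2ccccc2)c(OC)c1OC | intermediate
11 | 2,4‑bis(benzyloxy)‑3,5,6‑trimethoxybenzonitrile oxide | COc1c(OC)c(OCc2ccccc2)c(OC)c(OCc2ccccc2)c1C#[N+][O-] | intermediate
12 | 4‑ethynylanisole | C#Cc1ccc(OC)cc1 | starting material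
13 | 3‑[2,4‑bis(benzyloxy)‑3,5,6‑trimethoxyphenyl]‑5‑(4‑methoxyphenyl)isoxazole | COc1ccc(-c2cc(-c3c(OC)c(OC)c(OCc4ccccc4)c(OC)c3OCc3ccccc3)no2)cc1 | intermediate
14 | (Z)‑3‑amino‑3‑(2,4‑dihydroxy‑3,5,6‑trimethoxyphenyl)‑1‑(4‑methoxyphenyl)prop‑2‑en‑1‑one | COc1ccc(C(=O)/C=C(\N)c2c(O)c(OC)c(O)c(OC)c2OC)cc1 | intermediate
15 | 1‑(2,4‑dihydroxy‑3,5,6‑trimethoxyphenyl)‑3‑(4‑methoxyphenyl)propane‑1,3‑dione | COc1ccc(C(=O)CC(=O)c2c(O)c(OC)c(O)c(OC)c2OC)cc1 | intermediate
16 | 7‑hydroxy‑4',5,6,8‑tetramethoxyflavone | COc1ccc(-c2cc(=O)c3c(OC)c(OC)c(O)c(OC)c3o2)cc1 | target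

**Step count**

Total step count: 9. Longest linear sequence: 9 steps (1 to 16); compounds 7 and 12 are purchased.

**Steps most likely to fail, with fallbacks**

Step 7. The cycloaddition at the crowded dipole carbon may be slow, so that dimerisation to the furoxan or thermal rearrangement to the isocyanate consumes the dipole, and some 3,4‑regioisomer may form. The fallback sets out from 11 and comes back at 13. 4‑Methoxyacetophenone is condensed with pyrrolidine (cat. TsOH, toluene, reflux with water separation) to the enamine 1‑[1‑(4‑methoxyphenyl)ethenyl]pyrrolidine F1. This far more nucleophilic 2π partner should add to 11 at room temperature in CH2Cl2, its CH2 carbon bonding to the dipole carbon and the dipole oxygen to the amine‑bearing carbon, to give racemic 3‑[2,4‑bis(benzyloxy)‑3,5,6‑trimethoxyphenyl]‑5‑(4‑methoxyphenyl)‑5‑(pyrrolidin‑1‑yl)‑4,5‑dihydroisoxazole F2. Brief treatment of F2 with aq. HCl in THF eliminates pyrrolidine and aromatises the ring to isoxazole 13, with the regiochemistry fixed by the polarity of the enamine.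

Step 2. Electrophilic formylation of the free, very electron‑rich phenol may suffer from deactivation through O‑titanation, Lewis‑acid cleavage of methoxy groups or sluggish substitution at the doubly flanked position. The fallback sets out from 4 and comes back at 5, replacing electrophilic substitution by an aryllithium formylation. Phenol 4 is protected (MOMCl, i‑Pr2NEt, CH2Cl2) as 1‑(methoxymethoxy)‑2,3,5,6‑tetramethoxybenzene F3. The remaining ring hydrogen, flanked by two methoxy groups as in step 1, is lithiated (n‑BuLi, THF, 0 °C) and quenched with DMF to give 4‑(methoxymethoxy)‑2,3,5,6‑tetramethoxybenzaldehyde F4. Aqueous HCl in MeOH at 50 °C removes the acetal and returns aldehyde 5.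

Step 8. N–O hydrogenolysis may lag behind debenzylation on Pd/C, the catalyst may be slowed by the amine formed, or the enaminone may be over‑reduced on prolonged exposure. The fallback sets out from 13 and comes back at 14, separating the two reductive tasks. Reductive ring opening with Mo(CO)6 (zerovalent molybdenum) in MeCN–H2O at reflux should give (Z)‑3‑amino‑3‑[2,4‑bis(benzyloxy)‑3,5,6‑trimethoxyphenyl]‑1‑(4‑methoxyphenyl)prop‑2‑en‑1‑one F5. A short hydrogenolysis of F5 over 10% Pd/C in EtOAc then only has to remove the two benzyl ethers to reach 14.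

**Further compounds**

F1 | step 7 | 1‑[1‑(4‑methoxyphenyl)ethenyl]pyrrolidine | C=C(N1CCCC1)c1ccc(OC)cc1
F2 | step 7 | racemic 3‑[2,4‑bis(benzyloxy)‑3,5,6‑trimethoxyphenyl]‑5‑(4‑methoxyphenyl)‑5‑(pyrrolidin‑1‑yl)‑4,5‑dihydroisoxazole | COc1ccc(C2(N3CCCC3)CC(c3c(OC)c(OC)c(OCc4ccccc4)c(OC)c3OCc3ccccc3)=NO2)cc1
F3 | step 2 | 1‑(methoxymethoxy)‑2,3,5,6‑tetramethoxybenzene | COCOc1c(OC)c(OC)cc(OC)c1OC
F4 | step 2 | 4‑(methoxymethoxy)‑2,3,5,6‑tetramethoxybenzaldehyde | O=Cc1c(OC)c(OC)c(OCOC)c(OC)c1OC
F5 | step 8 | (Z)‑3‑amino‑3‑[2,4‑bis(benzyloxy)‑3,5,6‑trimethoxyphenyl]‑1‑(4‑methoxyphenyl)prop‑2‑en‑1‑one | COc1ccc(C(=O)/C=C(\N)c2c(OCc3ccccc3)c(OC)c(OCc3ccccc3)c(OC)c2OC)cc1
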